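The pyranone ring (O1, C2, C3, C4, C4a, C8a) is traced back to a seven-membered cyclic acetal, a 2-aryl-1,3-benzodioxepin-5-one, that carries one extra oxygen between C2 and C3. The key step, a chiral-acid-catalysed O-to-C shift (formal [1,2]-Wittig, Petasis–Ferrier-type ring contraction), exploits that C2 is both benzylic to the electron-rich B ring and bound to O1, hence a latent oxocarbenium carbon, while C3 is the oxygenated α-carbon of the C4 ketone. In one operation it should forge C2–C3, set both stereocentres trans and leave the expelled oxygen as the 3-hydroxyl, which is then methylated. The acetal is assembled from an α-hydroxylated, benzyl-protected acetophenone and O-benzylisovanillin.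

Key step: step 6

Assumption: the sense of induction of the chiral acid in step 6 cannot be assigned on paper; the catalyst enantiomer is chosen to favour the (2R,3R) series.

Step 1
Reactants: 1 1-(2,6-dihydroxy-4-methoxyphenyl)ethan-1-one
Product: 2 1-[2-(benzyloxy)-6-hydroxy-4-methoxyphenyl]ethan-1-one
Conditions: BnBr (1.0 equiv), K2CO3, acetone, rt → 40 °C
Reagents that add atoms: benzyl bromide, BrCc1ccccc1
Why: Williamson etherification of a symmetric diol; after the first alkylation the remaining phenol is locked in a hydrogen bond to the ketone and is far less nucleophilic, so mono-benzylation should dominate.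

Step 2
Reactants: 2 1-[2-(benzyloxy)-6-hydroxy-4-methoxyphenyl]ethan-1-one
Product: 4 1-[2-(benzyloxy)-3,6-dihydroxy-4-methoxyphenyl]ethan-1-one, via aryl potassium sulfate 3 (not isolated)
Conditions: K2S2O8, aq. KOH, pyridine, 0 → 20 °C; then 1 M HCl, Na2SO3, 70 °C
Reagents that add atoms: potassium peroxodisulfate, [K+].[K+].[O-]S(=O)(=O)OOS(=O)(=O)[O-]
Why: Elbs persulfate oxidation, in which the phenoxide of the free 6-OH is attacked by peroxodisulfate at its only para position (C3) and mild acid hydrolysis of the aryl sulfate 3 releases the new phenol.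

Step 3
Reactants: 4 1-[2-(benzyloxy)-3,6-dihydroxy-4-methoxyphenyl]ethan-1-one
Product: 5 1-[2,3-bis(benzyloxy)-6-hydroxy-4-methoxyphenyl]ethan-1-one
Conditions: BnBr (1.05 equiv), K2CO3, DMF, N2, rt
Reagents that add atoms: benzyl bromide, BrCc1ccccc1
Why: Williamson etherification, selective for the new 3-OH because the 6-OH is chelated to the carbonyl group and should react far more slowly.

Step 4
Reactants: 5 1-[2,3-bis(benzyloxy)-6-hydroxy-4-methoxyphenyl]ethan-1-one
Product: 8 1-[2,3-bis(benzyloxy)-6-hydroxy-4-methoxyphenyl]-2-hydroxyethan-1-one, via bis-silyl enol ether 6 (not isolated), via bis-silylated ketol 7 (not isolated)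
Conditions: TMSOTf, Et3N, CH2Cl2, 0 °C; mCPBA, NaHCO3, CH2Cl2, −20 → 0 °C; then 1 M HCl, THF, rt
Reagents that add atoms: meta-chloroperoxybenzoic acid, OOC(=O)c1cccc(Cl)c1
Why: Rubottom oxidation, in which the silyl enol ether of the methyl ketone (phenol masked in the flask as its TMS ether) is epoxidised, the silyloxy epoxide rearranges by silyl shift to the α-silyloxy ketone, and mild acid removes both silyl groups.

Step 5
Reactants: 8 1-[2,3-bis(benzyloxy)-6-hydroxy-4-methoxyphenyl]-2-hydroxyethan-1-one; 9 3-(benzyloxy)-4-methoxybenzaldehyde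
Product: 11 rac-6,7-bis(benzyloxy)-2-[3-(benzyloxy)-4-methoxyphenyl]-8-methoxy-2H-1,3-benzodioxepin-5(4H)-one, via dimethyl acetal 10 (not isolated)
Conditions: 9, HC(OMe)3, PPTS (5 mol %), PhMe, rt; then 8, 4 Å MS, 45 °C, reduced pressure
Reagents that add atoms: none
Why: Acid-catalysed transacetalisation of the dimethyl acetal 10 with the phenol/primary alcohol pair of 8, driven by removal of methanol; PPTS should be too weak to enolise the ketone, so the seven-membered acetal is expected to survive, racemic at C2.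

Step 6
Reactants: 11 rac-6,7-bis(benzyloxy)-2-[3-(benzyloxy)-4-methoxyphenyl]-8-methoxy-2H-1,3-benzodioxepin-5(4H)-one
Product: 13 (2R,3R)-5,6-bis(benzyloxy)-2-[3-(benzyloxy)-4-methoxyphenyl]-3-hydroxy-7-methoxy-2,3-dihydro-4H-chromen-4-one, via aryloxycarbenium enediol cation 12 (not isolated)
Conditions: 3,3'-bis(2,4,6-triisopropylphenyl)-BINOL N-triflylphosphoramide (10 mol %, the enantiomer that delivers (2R,3R)-13), PhMe, 5 Å MS, −20 °C → rt
Reagents that add atoms: none
Why: Proposed new method: the chiral acid protonates O3 and ionises the C2–O3 bond of either enantiomer of 11 to the same planar aryloxycarbenium ion 12, stabilised by O1 and by the 4-methoxyphenyl ring, while the liberated α-hydroxy ketone tautomerises to its (Z)-enediol within the chiral ion pair. The enediol carbon that was C4H2 then adds to the carbenium carbon, so the seven-membered ring O1–C2–O3–C4–C5–C5a–C9a contracts to the six-membered pyranone and O3 leaves the ring as the 3-hydroxyl, a formal acid-mediated [1,2]-Wittig (O-to-C) shift. The closest known reaction type is the Petasis–Ferrier rearrangement of cyclic enol acetals, including its chiral phosphoric acid-catalysed ring-contracting variants on seven-membered vinyl acetals, and the pyranone ring closes in the same 6-(enolendo)-endo-trig mode. C2 is controlled by the chiral counter-anion, which hydrogen-bonds the enediol and shields one face of the E-oxocarbenium ion; C3 is controlled by C2 through a half-chair transition state with aryl and hydroxyl pseudo-equatorial, and any cis isomer should equilibrate to trans by acid-catalysed enolisation at C3 without touching C2. The step needs productive C2–O3 rather than C2–O1 cleavage and attack through the former CH2 carbon rather than the aryl-bearing enediol carbon: O1-cleavage can only re-close, and attack through the CH2 carbon gives the six-membered conjugated aryl ketone instead of a crowded 3-formyl-dihydrobenzofuran.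

Step 7
Reactants: 13 (2R,3R)-5,6-bis(benzyloxy)-2-[3-(benzyloxy)-4-methoxyphenyl]-3-hydroxy-7-methoxy-2,3-dihydro-4H-chromen-4-one
Product: 14 (2R,3R)-5,6-bis(benzyloxy)-2-[3-(benzyloxy)-4-methoxyphenyl]-3,7-dimethoxy-2,3-dihydro-4H-chromen-4-one
Conditions: MeOTf, 2,6-di-tert-butyl-4-methylpyridine, CH2Cl2, 0 °C → rt
Reagents that add atoms: methyl trifluoromethanesulfonate, COS(=O)(=O)C(F)(F)F
Why: O-Methylation of a hindered, base-sensitive α-hydroxy ketone with methyl triflate and a non-nucleophilic pyridine base; no enolate is formed, so C2 and C3 should keep their configuration.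

Step 8
Reactants: 14 (2R,3R)-5,6-bis(benzyloxy)-2-[3-(benzyloxy)-4-methoxyphenyl]-3,7-dimethoxy-2,3-dihydro-4H-chromen-4-one
Product: 15 (2R,3R)-5,6-dihydroxy-2-(3-hydroxy-4-methoxyphenyl)-3,7-dimethoxy-2,3-dihydro-4H-chromen-4-one
Conditions: H2 (1 atm), 10% Pd/C, EtOAc–MeOH, rt
Reagents that add atoms: none
Why: Hydrogenolysis of the three benzyl aryl ethers over Pd/C, which should be much faster than reduction of the C4 ketone or cleavage of the cyclic benzylic C2–O1 bond; no stereocentre is touched.

Compound list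
1 | 1-(2,6-dihydroxy-4-methoxyphenyl)ethan-1-one | CC(=O)c1c(O)cc(OC)cc1O | starting material
2 | 1-[2-(benzyloxy)-6-hydroxy-4-methoxyphenyl]ethan-1-one | CC(=O)c1c(OCc2ccccc2)cc(OC)cc1O | intermediate
3 | potassium 3-acetyl-2-(benzyloxy)-4-hydroxy-6-methoxyphenyl sulfate (not isolated) | CC(=O)c1c(OCc2ccccc2)c(OS(=O)(=O)[O-])c(OC)cc1O.[K+] | intermediate
4 | 1-[2-(benzyloxy)-3,6-dihydroxy-4-methoxyphenyl]ethan-1-one | CC(=O)c1c(OCc2ccccc2)c(O)c(OC)cc1O | intermediate
5 | 1-[2,3-bis(benzyloxy)-6-hydroxy-4-methoxyphenyl]ethan-1-one | CC(=O)c1c(OCc2ccccc2)c(OCc2ccccc2)c(OC)cc1O | intermediate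
6 | {1-[2,3-bis(benzyloxy)-4-methoxy-6-(trimethylsilyloxy)phenyl]ethenyloxy}trimethylsilane (not isolated) | C=C(O[Si](C)(C)C)c1c(OCc2ccccc2)c(OCc2ccccc2)c(OC)cc1O[Si](C)(C)C | intermediate
7 | 1-[2,3-bis(benzyloxy)-4-methoxy-6-(trimethylsilyloxy)phenyl]-2-(trimethylsilyloxy)ethan-1-one (not isolated) | C[Si](C)(C)OCC(=O)c1c(OCc2ccccc2)c(OCc2ccccc2)c(OC)cc1O[Si](C)(C)C | intermediate
8 | 1-[2,3-bis(benzyloxy)-6-hydroxy-4-methoxyphenyl]-2-hydroxyethan-1-one | O=C(CO)c1c(OCc2ccccc2)c(OCc2ccccc2)c(OC)cc1O | intermediate
9 | 3-(benzyloxy)-4-methoxybenzaldehyde | COc1ccc(C=O)cc1OCc1ccccc1 | starting material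
10 | 2-(benzyloxy)-4-(dimethoxymethyl)-1-methoxybenzene (not isolated) | COc1ccc(C(OC)OC)cc1OCc1ccccc1 | intermediate
11 | rac-6,7-bis(benzyloxy)-2-[3-(benzyloxy)-4-methoxyphenyl]-8-methoxy-2H-1,3-benzodioxepin-5(4H)-one | O=C1COC(c2ccc(OC)c(OCc3ccccc3)c2)Oc2cc(OC)c(OCc3ccccc3)c(OCc3ccccc3)c21 | intermediate
12 | ring-opened aryloxycarbenium (Z)-enediol cation, ion pair with the catalyst anion (not isolated) | O/C=C(\O)c1c(OCc2ccccc2)c(OCc2ccccc2)c(OC)cc1[O+]=Cc1ccc(OC)c(OCc2ccccc2)c1 | intermediate
13 | (2R,3R)-5,6-bis(benzyloxy)-2-[3-(benzyloxy)-4-methoxyphenyl]-3-hydroxy-7-methoxy-2,3-dihydro-4H-chromen-4-one | COc1ccc([C@H]2Oc3cc(OC)c(OCc4ccccc4)c(OCc4ccccc4)c3C(=O)[C@@H]2O)cc1OCc1ccccc1 | intermediate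
14 | (2R,3R)-5,6-bis(benzyloxy)-2-[3-(benzyloxy)-4-methoxyphenyl]-3,7-dimethoxy-2,3-dihydro-4H-chromen-4-one | COc1ccc([C@H]2Oc3cc(OC)c(OCc4ccccc4)c(OCc4ccccc4)c3C(=O)[C@@H]2OC)cc1OCc1ccccc1 | intermediate
15 | (2R,3R)-5,6-dihydroxy-2-(3-hydroxy-4-methoxyphenyl)-3,7-dimethoxy-2,3-dihydro-4H-chromen-4-one | COc1ccc([C@H]2Oc3cc(OC)c(O)c(O)c3C(=O)[C@@H]2OC)cc1O | target

Total step count: 8
Longest linear sequence: 8 steps (1 → 15); aldehyde 9 enters unchanged in step 5.

Steps most likely to fail

Step 6 (Proposed new method). The ion pair may discriminate the two faces of the oxocarbenium ion poorly, so that the product is formed with low enantiomeric purity. The cation may also re-close or oligomerise instead of forming the C2–C3 bond. The fallback uses known chemistry, sets out from 5 and returns at 13. The free phenol of 5 is protected with MOMCl/i-Pr2NEt as 1-[2,3-bis(benzyloxy)-4-methoxy-6-(methoxymethoxy)phenyl]ethan-1-one F1. Claisen–Schmidt condensation of F1 with 9 (KOH, EtOH) should give the E-chalcone F2. Juliá–Colonna epoxidation (poly-L-leucine, urea–H2O2, DBU, THF) should give the (2R,3S)-epoxy ketone F3. Methanolic HCl then removes the MOM group, and the freed phenol opens the epoxide at the benzylic carbon with inversion (6-endo), which should give the trans-(2R,3R)-dihydroflavonol 13.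

Step 5. The seven-membered ring may fail to close, leaving open-chain mixed acetals or oligomers, or the acetal may rearrange prematurely and unselectively under the acidic conditions. The fallback sets out from 8 and returns at 11 by oxidative instead of condensative C–O bond formation. The primary hydroxyl of 8 is etherified under CSA catalysis with 3-(benzyloxy)-4-methoxybenzyl 2,2,2-trichloroacetimidate F4, made from commercial [3-(benzyloxy)-4-methoxyphenyl]methanol with Cl3CCN/DBU. This should give the ω-arylmethyl ether F5. Anhydrous DDQ (CH2Cl2, 4 Å MS, 0 °C) then oxidises the electron-rich benzylic ether to its oxocarbenium ion, which the ortho phenol traps to close the acetal 11, in the manner of p-methoxybenzylidene acetal formation from PMB ethers.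

Step 2. Persulfate oxidations typically suffer from over-oxidation to quinoid material and incomplete conversion, and the benzyl ether may be partly lost during sulfate hydrolysis. The fallback sets out from 2 and returns at 4. Teuber oxidation with Fremy's salt (KH2PO4 buffer, acetone–water) should convert the phenol into 2-acetyl-3-(benzyloxy)-5-methoxy-1,4-benzoquinone F6. Reduction of F6 with aqueous Na2S2O4 should give the hydroquinone 4 without any acidic hydrolysis.

Further compounds
F1 | step 6 | 1-[2,3-bis(benzyloxy)-4-methoxy-6-(methoxymethoxy)phenyl]ethan-1-one | CC(=O)c1c(OCc2ccccc2)c(OCc2ccccc2)c(OC)cc1OCOC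
F2 | step 6 | (E)-1-[2,3-bis(benzyloxy)-4-methoxy-6-(methoxymethoxy)phenyl]-3-[3-(benzyloxy)-4-methoxyphenyl]prop-2-en-1-one | COCOc1cc(OC)c(OCc2ccccc2)c(OCc2ccccc2)c1C(=O)/C=C/c1ccc(OC)c(OCc2ccccc2)c1
F3 | step 6 | [2,3-bis(benzyloxy)-4-methoxy-6-(methoxymethoxy)phenyl]{(2R,3S)-3-[3-(benzyloxy)-4-methoxyphenyl]oxiran-2-yl}methanone | COCOc1cc(OC)c(OCc2ccccc2)c(OCc2ccccc2)c1C(=O)[C@@H]1O[C@H]1c1ccc(OC)c(OCc2ccccc2)c1
F4 | step 5 | 3-(benzyloxy)-4-methoxybenzyl 2,2,2-trichloroacetimidate | COc1ccc(COC(=N)C(Cl)(Cl)Cl)cc1OCc1ccccc1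
F5 | step 5 | 1-[2,3-bis(benzyloxy)-6-hydroxy-4-methoxyphenyl]-2-{[3-(benzyloxy)-4-methoxyphenyl]methoxy}ethan-1-one | O=C(COCc1ccc(OC)c(OCc2ccccc2)c1)c1c(OCc2ccccc2)c(OCc2ccccc2)c(OC)cc1O
F6 | step 2 | 2-acetyl-3-(benzyloxy)-5-methoxy-1,4-benzoquinone | CC(=O)C1=C(OCc2ccccc2)C(=O)C(OC)=CC1=O
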